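**Plan**

- Retrosynthetic cuts: the ketone C(=O)–aryl bond to the prenylated ring A; the prenyl CH2–ring A bond; and, in the pyran ring, both C4–C4a and C3–C2. The last pair excises C3H=C4H as acetylene and leaves an aryl ether ArO1–C2Me2–CO2R of 2,4-dihydroxybenzaldehyde.
- Enabling feature: C2 is a quaternary carbon on the ring oxygen O1, so its carboxylic acid derivative gives a tertiary α-aryloxy radical on decarboxylation. C4a is a free ortho CH of the electron-rich resorcinol ring B. An alkyne can be stitched between the two in a radical [4+2] annulation that closes the six-membered pyran ring.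
- Forward, ring B: O4-alkylation of 2,4-dihydroxybenzaldehyde, TIPS on the chelated OH (protecting and steering group), redox-active ester, then photoredox annulation with acetylene to the linear chromene aldehyde.
- Forward, ring A and union: ortho-lithiation, cupration and prenylation of MOM-protected 3-bromophenol; aryllithium addition to the chromene aldehyde, oxidation to the benzophenone, removal of both protecting groups in one pot.
- Stereochemistry: the target has no stereocentre and no E/Z element (C3=C4 is cis in the ring, the prenyl alkene carries two methyls), so it is one achiral compound. The only stereocentre on the way, carbinol 16, is racemic and is erased by the oxidation.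

Key step: step 4

**Route**

Step 1
Reactants: 1 2,4-dihydroxybenzaldehyde; 2 tert-butyl 2-bromo-2-methylpropanoate
Product: 3 tert-butyl 2-(4-formyl-3-hydroxyphenoxy)-2-methylpropanoate
Conditions: K2CO3 (1.2 equiv), 2 (2 equiv), DMF, 70 °C
Reagents that add atoms: none
Why: Williamson-type O-alkylation as used for fibrate esters: with one equivalent of carbonate only the 4-OH, which is the more acidic phenol and is not held in the hydrogen bond to the formyl group, is deprotonated and attacks the tertiary α-bromo ester, so the chelated 2-OH stays free.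

Step 2
Reactants: 3 tert-butyl 2-(4-formyl-3-hydroxyphenoxy)-2-methylpropanoate
Product: 4 tert-butyl 2-{4-formyl-3-[tri(propan-2-yl)silyloxy]phenoxy}-2-methylpropanoate
Conditions: TIPSCl, imidazole, DMAP (cat.), DMF, rt
Reagents that add atoms: triisopropylsilyl chloride, CC(C)[Si](Cl)(C(C)C)C(C)C
Why: Standard silylation of a phenol with silyl chloride and imidazole, which tolerates the aldehyde and the tert-butyl ester; the bulky TIPS group serves as protecting group and as the steric shield for step 4.

Step 3
Reactants: 4 tert-butyl 2-{4-formyl-3-[tri(propan-2-yl)silyloxy]phenoxy}-2-methylpropanoate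
Product: 6 1,3-dioxoisoindolin-2-yl 2-{4-formyl-3-[tri(propan-2-yl)silyloxy]phenoxy}-2-methylpropanoate, via carboxylic acid 5 (not isolated)
Conditions: TFA, CH2Cl2, 0 °C to rt; evaporation with toluene; then N-hydroxyphthalimide, DIC, DMAP (cat.), CH2Cl2, rt
Reagents that add atoms: N-hydroxyphthalimide, O=C1c2ccccc2C(=O)N1O
Why: Acidolysis of the tert-butyl ester (loss of isobutene via the tert-butyl cation) leaves the aryl TIPS ether and the aldehyde untouched, and Steglich-type carbodiimide coupling of the hindered acid with N-hydroxyphthalimide gives the redox-active ester needed for reductive decarboxylation.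

Step 4
Reactants: 6 1,3-dioxoisoindolin-2-yl 2-{4-formyl-3-[tri(propan-2-yl)silyloxy]phenoxy}-2-methylpropanoate; 7 acetylene
Product: 8 2,2-dimethyl-7-[tri(propan-2-yl)silyloxy]-2H-chromene-6-carbaldehyde
Conditions: acetylene (1 atm, saturated solution), fac-Ir(ppy)3 (1 mol %), DMSO, 450 nm LEDs, rt
Reagents that add atoms: none
Why: Proposed new method: photoexcited fac-Ir(ppy)3 (about −1.7 V vs SCE) transfers an electron to the N-acyloxyphthalimide 6 (about −1.3 V), which loses CO2 and phthalimide anion to give the tertiary α-aryloxy radical ArO–C•Me2; this nucleophilic radical adds to acetylene, the rapidly inverting β-alkylvinyl σ-radical attacks the ortho CH para to the silyloxy group, and the cyclohexadienyl radical is oxidised by Ir(IV) and deprotonated by phthalimide anion, so the cycle is redox-neutral and needs no terminal oxidant or reductant. The closest known reaction types are photoredox decarboxylative alkylation–cyclisation–rearomatisation cascades of redox-active esters (N-arylacrylamides to oxindoles, 2-isocyanobiaryls to phenanthridines), radical additions to acetylene gas, and vinyl-radical ortho-cyclisations of aryl propargyl ethers and aryl alkynoates to chromenes and coumarins; new is the intermolecular formal [4+2] of an α-aryloxyalkyl radical with acetylene. The pyran ring closes by six-membered ortho attack of the vinyl radical on the arene (homolytic aromatic substitution, 6-endo with respect to the C4a=C8a bond), the competing 5-exo ipso attack at the oxygen-bearing carbon having no productive exit. No stereocentre is formed and the C3=C4 bond is cis by ring constraint. The step needs regioselection between the two ortho positions of the aryl ether: the position between the two oxygens is flanked by the O–CMe2 tether and by the TIPS ether, whose silyl group is pushed towards it by the neighbouring formyl group, so closure should go to the open position and give the linear 6-formyl-7-silyloxy chromene. Chemoselectivity rests on the redox window (the aldehyde and the aryl silyl ether are not reduced by the excited catalyst) and on a high acetylene concentration that lets addition outrun oxidation of the α-aryloxy radical to the oxocarbenium ion.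

Step 5
Reactants: 9 3-bromophenol
Product: 10 1-bromo-3-(methoxymethoxy)benzene
Conditions: MOMCl, i-Pr2NEt, CH2Cl2, 0 °C to rt
Reagents that add atoms: chloromethyl methyl ether, COCCl
Why: Standard MOM protection of a phenol; the acetal is the ortho-directing group for step 6 and is stable to organolithium reagents.

Step 6
Reactants: 10 1-bromo-3-(methoxymethoxy)benzene; 11 1-bromo-3-methylbut-2-ene (prenyl bromide)
Product: 14 1-bromo-3-(methoxymethoxy)-2-(3-methylbut-2-en-1-yl)benzene, via aryllithium 12 (not isolated), via arylcopper reagent 13 (not isolated)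
Conditions: LDA, THF, −78 °C; CuBr·SMe2, −78 °C; then 11, −78 to −20 °C
Reagents that add atoms: none
Why: Directed ortho-metalation: LDA removes the proton flanked by Br and OMOM at −78 °C, transmetalation to copper stops loss of LiBr to an aryne, and the arylcopper reagent is allylated at the primary carbon of prenyl bromide (SN2 allylic substitution), as in known prenylations of lithiated MOM-protected phenols.

Step 7
Reactants: 14 1-bromo-3-(methoxymethoxy)-2-(3-methylbut-2-en-1-yl)benzene; 8 2,2-dimethyl-7-[tri(propan-2-yl)silyloxy]-2H-chromene-6-carbaldehyde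
Product: 16 (RS)-{2,2-dimethyl-7-[tri(propan-2-yl)silyloxy]-2H-chromen-6-yl}[3-(methoxymethoxy)-2-(3-methylbut-2-en-1-yl)phenyl]methanol, via aryllithium 15 (not isolated)
Conditions: n-BuLi, THF, −78 °C; then 8, −78 °C; AcOH quench at −78 °C
Reagents that add atoms: none
Why: Bromine–lithium exchange is faster than any deprotonation at −78 °C and the aryllithium adds 1,2 to the aldehyde; the new carbinol stereocentre forms racemic and is removed in step 8, and the cold acidic quench is meant to stop migration of the silyl group to the alkoxide.

Step 8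
Reactants: 16 (RS)-{2,2-dimethyl-7-[tri(propan-2-yl)silyloxy]-2H-chromen-6-yl}[3-(methoxymethoxy)-2-(3-methylbut-2-en-1-yl)phenyl]methanol
Product: 17 {2,2-dimethyl-7-[tri(propan-2-yl)silyloxy]-2H-chromen-6-yl}[3-(methoxymethoxy)-2-(3-methylbut-2-en-1-yl)phenyl]methanone
Conditions: Dess–Martin periodinane, NaHCO3, CH2Cl2, 0 °C to rt
Reagents that add atoms: none
Why: Dess–Martin oxidation of a secondary diaryl carbinol to the ketone under buffered, non-acidic conditions that leave both alkenes, the MOM acetal and the silyl ether intact.

Step 9
Reactants: 17 {2,2-dimethyl-7-[tri(propan-2-yl)silyloxy]-2H-chromen-6-yl}[3-(methoxymethoxy)-2-(3-methylbut-2-en-1-yl)phenyl]methanone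
Product: 19 Cudraphenone A [(7-hydroxy-2,2-dimethyl-2H-chromen-6-yl)[3-hydroxy-2-(3-methylbut-2-en-1-yl)phenyl]methanone], via phenol 18 (not isolated)
Conditions: TBAF, THF, 0 °C; then 3 M HCl, MeOH, rt to 40 °C
Reagents that add atoms: none
Why: Fluoride cleaves the aryl silyl ether at 0 °C, and methanolic HCl then transacetalises the MOM ether under mild conditions of the kind used for prenylated and chromene-bearing phenols, which should avoid acid-induced cyclisation of the prenyl group onto the free phenol.

**Compound list**

1 | 2,4-dihydroxybenzaldehyde | O=Cc1ccc(O)cc1O | starting material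
2 | tert-butyl 2-bromo-2-methylpropanoate | CC(C)(C)OC(=O)C(C)(C)Br | starting material
3 | tert-butyl 2-(4-formyl-3-hydroxyphenoxy)-2-methylpropanoate | CC(C)(C)OC(=O)C(C)(C)Oc1ccc(C=O)c(O)c1 | intermediate
4 | tert-butyl 2-{4-formyl-3-[tri(propan-2-yl)silyloxy]phenoxy}-2-methylpropanoate | CC(C)(C)OC(=O)C(C)(C)Oc1ccc(C=O)c(O[Si](C(C)C)(C(C)C)C(C)C)c1 | intermediate
5 | 2-{4-formyl-3-[tri(propan-2-yl)silyloxy]phenoxy}-2-methylpropanoic acid (not isolated) | OC(=O)C(C)(C)Oc1ccc(C=O)c(O[Si](C(C)C)(C(C)C)C(C)C)c1 | intermediate
6 | 1,3-dioxoisoindolin-2-yl 2-{4-formyl-3-[tri(propan-2-yl)silyloxy]phenoxy}-2-methylpropanoate | O=C(ON1C(=O)c2ccccc2C1=O)C(C)(C)Oc1ccc(C=O)c(O[Si](C(C)C)(C(C)C)C(C)C)c1 | intermediate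
7 | acetylene (ethyne) | C#C | starting material
8 | 2,2-dimethyl-7-[tri(propan-2-yl)silyloxy]-2H-chromene-6-carbaldehyde | CC1(C)C=Cc2cc(C=O)c(O[Si](C(C)C)(C(C)C)C(C)C)cc2O1 | intermediate
9 | 3-bromophenol | Oc1cccc(Br)c1 | starting material
10 | 1-bromo-3-(methoxymethoxy)benzene | COCOc1cccc(Br)c1 | intermediate
11 | 1-bromo-3-methylbut-2-ene (prenyl bromide) | CC(C)=CCBr | starting material
12 | [2-bromo-6-(methoxymethoxy)phenyl]lithium (not isolated) | [Li]c1c(Br)cccc1OCOC | intermediate
13 | [2-bromo-6-(methoxymethoxy)phenyl]copper (not isolated) | [Cu]c1c(Br)cccc1OCOC | intermediate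
14 | 1-bromo-3-(methoxymethoxy)-2-(3-methylbut-2-en-1-yl)benzene | CC(C)=CCc1c(Br)cccc1OCOC | intermediate
15 | [3-(methoxymethoxy)-2-(3-methylbut-2-en-1-yl)phenyl]lithium (not isolated) | [Li]c1cccc(OCOC)c1CC=C(C)C | intermediate
16 | (RS)-{2,2-dimethyl-7-[tri(propan-2-yl)silyloxy]-2H-chromen-6-yl}[3-(methoxymethoxy)-2-(3-methylbut-2-en-1-yl)phenyl]methanol, racemic | CC(C)=CCc1c(OCOC)cccc1C(O)c1cc2C=CC(C)(C)Oc2cc1O[Si](C(C)C)(C(C)C)C(C)C | intermediate
17 | {2,2-dimethyl-7-[tri(propan-2-yl)silyloxy]-2H-chromen-6-yl}[3-(methoxymethoxy)-2-(3-methylbut-2-en-1-yl)phenyl]methanone | CC(C)=CCc1c(OCOC)cccc1C(=O)c1cc2C=CC(C)(C)Oc2cc1O[Si](C(C)C)(C(C)C)C(C)C | intermediate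
18 | (7-hydroxy-2,2-dimethyl-2H-chromen-6-yl)[3-(methoxymethoxy)-2-(3-methylbut-2-en-1-yl)phenyl]methanone (not isolated) | CC(C)=CCc1c(OCOC)cccc1C(=O)c1cc2C=CC(C)(C)Oc2cc1O | intermediate
19 | Cudraphenone A, (7-hydroxy-2,2-dimethyl-2H-chromen-6-yl)[3-hydroxy-2-(3-methylbut-2-en-1-yl)phenyl]methanone, achiral | CC(C)=CCc1c(O)cccc1C(=O)c1cc2c(cc1O)OC(C)(C)C=C2 | target

**Step count and risks**

Total steps: 9. Longest linear sequence: 7 (steps 1, 2, 3, 4, 7, 8, 9); steps 5 and 6 form the second branch.

Steps most likely to fail:

1. Step 4 (proposed new method). The addition of the tertiary α-aryloxy radical to acetylene may be too slow, so that oxidation of the radical wins. The vinyl radical may attack the ipso carbon instead of the ortho carbon, or close at the position between the two oxygens, and it may take a hydrogen atom from the solvent before ring closure. The fallback uses known Heck chemistry and fixes the position through a halogen. It sets out from 1. Iodination with ICl in AcOH should go mainly para to the 2-OH and ortho to the 4-OH and give 2,4-dihydroxy-5-iodobenzaldehyde F1. Heck coupling with 2-methylbut-3-en-2-ol (Pd(OAc)2, P(o-tol)3, Et3N, DMF, 90 °C) would give 2,4-dihydroxy-5-[(1E)-3-hydroxy-3-methylbut-1-en-1-yl]benzaldehyde F2. Acid-catalysed cyclodehydration through the allyl cation (PPTS, toluene, 80 °C), with the neighbouring 4-OH attacking the tertiary terminus, would give 7-hydroxy-2,2-dimethyl-2H-chromene-6-carbaldehyde F3. Silylation (TIPSCl, imidazole, DMF) returns to the route at 8.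

2. Step 7. The TIPS group may migrate from the phenolic oxygen to the neighbouring lithium alkoxide before the quench, which would block the oxidation of step 8. The fallback gives up the silyl group at this stage instead of defending it. It sets out from 8 (with aryllithium 15 as in step 7). The addition mixture would be warmed to 0 °C so that the silyl shift runs to completion, giving the benzylic silyl ether 2,2-dimethyl-6-{[3-(methoxymethoxy)-2-(3-methylbut-2-en-1-yl)phenyl][tri(propan-2-yl)silyloxy]methyl}-2H-chromen-7-ol F4. TBAF in THF would give the phenol–carbinol 6-{hydroxy[3-(methoxymethoxy)-2-(3-methylbut-2-en-1-yl)phenyl]methyl}-2,2-dimethyl-2H-chromen-7-ol F5. Chemoselective benzylic oxidation with activated MnO2 in CH2Cl2, which leaves the phenol alone, would give 18, where the route is rejoined and only the methanolic HCl stage of step 9 remains.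

3. Step 6. The ortho-bromoaryllithium may lose LiBr to an aryne before transmetalation, and the allylic substitution may go with transposition (SN2′) to the 1,1-dimethylallyl isomer. The fallback replaces the copper-mediated allylation by a palladium-catalysed cross-coupling. It sets out from 10. Lithiation with LDA at −78 °C and an immediate quench with iodine at that temperature would give 1-bromo-2-iodo-3-(methoxymethoxy)benzene F6. Stille coupling at the more reactive C–I bond with tributyl(3-methylbut-2-en-1-yl)stannane (Pd(PPh3)4, DMF, 80 °C) should give the linear prenyl arene and returns to the route at 14.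

**Further compounds**

F1 | step 4 | 2,4-dihydroxy-5-iodobenzaldehyde | O=Cc1cc(I)c(O)cc1O
F2 | step 4 | 2,4-dihydroxy-5-[(1E)-3-hydroxy-3-methylbut-1-en-1-yl]benzaldehyde | CC(C)(O)/C=C/c1cc(C=O)c(O)cc1O
F3 | step 4 | 7-hydroxy-2,2-dimethyl-2H-chromene-6-carbaldehyde | CC1(C)C=Cc2cc(C=O)c(O)cc2O1
F4 | step 7 | 2,2-dimethyl-6-{[3-(methoxymethoxy)-2-(3-methylbut-2-en-1-yl)phenyl][tri(propan-2-yl)silyloxy]methyl}-2H-chromen-7-ol, racemic | CC(C)=CCc1c(OCOC)cccc1C(O[Si](C(C)C)(C(C)C)C(C)C)c1cc2C=CC(C)(C)Oc2cc1O
F5 | step 7 | 6-{hydroxy[3-(methoxymethoxy)-2-(3-methylbut-2-en-1-yl)phenyl]methyl}-2,2-dimethyl-2H-chromen-7-ol, racemic | CC(C)=CCc1c(OCOC)cccc1C(O)c1cc2C=CC(C)(C)Oc2cc1O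
F6 | step 6 | 1-bromo-2-iodo-3-(methoxymethoxy)benzene | COCOc1cccc(Br)c1I
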